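## Analysis of the target

The target 46 is a cis-fused hydroazulene: a cyclopentane (C1, C2, C3, C3a, C8a) shares the C3a–C8a bond with a cycloheptane (C3a, C4 to C8, C8a) that carries a gem-dimethyl group at C4 and an exocyclic methylidene at C8. The quaternary carbon C1 bears a methyl group and a side chain made of the methine C1′, its acetoxymethyl carbon C2′ and a γ-butyrolactone (C2″ carbonyl, C3″ with the second acetate, C4″ bonded to C1′, C5″ as OCH2). There are six stereocentres: C3a, C8a and C1 in the bicycle, where the two ring-fusion hydrogens and the side chain lie on the convex face and the C1 methyl group on the concave face next to C8, and C1′, C4″ and C3″ in the side chain, where the C3″ acetate is trans to C1′ on the lactone. The sensitive groups are the α-acetoxy lactone and the primary acetate, which do not tolerate strong base or hydride, and the 1,1-disubstituted alkene, which migrates into the ring under acid and is attacked by boranes; C8a is epimerisable whenever C8 is a ketone. The hard problems are the all-carbon quaternary centre C1 wedged between the tertiary carbons C8a and C1′, the ring-fusion carbon C3a next to the fully substituted C4, and the relay of stereochemical information from the bicycle to C1′ across a single bond. The strategy rests on one structural relation: if C1 and C1′ are joined by a double bond, the oxygen on C2′ is allylic to C1, and the ring methylene C2 sits two carbons from C3a, so a propanoyl chain on C3a (C3, C2 and a carboxyl carbon) esterified with that oxygen gives a nine-membered lactone containing C3a, C8a, C1, C1′ and C2′. In that lactone C2, as an ester enolate carbon, and C1 are the two ends of a [3,3] array, and the shift forms C1–C2, closes the cyclopentane and leaves C1 as a quaternary carbon bearing a vinyl group (C1′=C2′).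

## Retrosynthetic reasoning

46 ⇒ 45 ⇒ 44. The C8=CH2 bond is cut first, back to ketone 45 and then to ketal 44. The alkene is introduced last because it would be hydroborated in the reduction that makes C2′ an alcohol and could migrate under acid. The forward methylenation must therefore work on a hindered ketone with an epimerisable α-carbon, beside two acetates and a lactone, which calls for a non-basic titanium–methylene reagent.

44 ⇒ 43 ⇒ 42 ⇒ 41. The acetates go back to diol 43, the C2′ hydroxyl to the carboxyl group of acid 42, and this to benzyl ester 41. A benzyl ester is chosen because hydrogenolysis frees the acid without acid (ketal) or base (lactone); the free acid can then be reduced in the presence of the lactone.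

41 ⇒ 37 + 38. The C1′–C4″ bond and the C3″–O bond are cut together: ester enolate 39, made from 37, adds to furan-2(5H)-one 38, and lactone enolate 40 is oxidised at C3″. This is the only cut that brings in the intact lactone in one operation and creates the three side-chain stereocentres together. The forward step has to differentiate the faces of the enolate (through C1) and of 38.

37 ⇒ 36 ⇒ 34 ⇒ 33 ⇒ 31 ⇒ 28 ⇒ 25. The acetic ester arm is traced through acid 36 and alcohol 34 to silyl ether 33. The C2 methylene comes from radical decarboxylation of acid 31, and the side-chain oxygen from hydroboration of the vinyl group of 25, isolated as lactone 28. The vinyl group is converted before the carboxyl group is removed: a C2 radical next to a quaternary carbon that still carries a vinyl group could close onto it and reopen with 1,2-vinyl migration, which would destroy C1.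

25 ⇒ 22 (key disconnection). The C1–C2 bond is cut and the C2 carboxyl carbon is reconnected through oxygen to C2′, with C1=C1′ as a (Z)-alkene. This one cut removes the cyclopentane and the quaternary centre at once and leaves a bicyclic lactone whose only stereocentres are C3a and C8a. The forward Ireland–Claisen shift has to deliver C2 to the face of C1 that puts the vinyl group cis to the ring-fusion hydrogens.

22 ⇒ 20 ⇒ 18 ⇒ 17. The lactone C–O bond is opened to seco acid 20, which comes from ester 18 and this from ketone 17. The ketal is put on as soon as C8a exists, because in 17 that centre is both α to the ketone and allylic.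

17 ⇒ 13 + 15. The C3a–C3 bond is cut: conjugate addition of zinc reagent 15 (from ethyl 3-iodopropanoate 14) to dienone 13 under a chiral copper catalyst sets C3a, and kinetic protonation of enolate 16 sets C8a cis to it.

13 ⇒ 6 + 12. The C8a–C1 bond is a palladium-catalysed Negishi coupling of iodoenone 6 with alkenylzinc 12. The (Z)-geometry comes from iodide 10, and via 9 from the trans-hydroalumination and iodination of but-2-yn-1-ol 7.

6 ⇒ 5 ⇒ 3 ⇒ 2 ⇒ 1. Enone 5 is the one-carbon ring enlargement of silyl enol ether 2, whose regiochemistry and gem-dimethyl group both come from conjugate methylation of 3-methylcyclohex-2-en-1-one 1. The regiodefined enol ether places the inserted CH2 so that the enone double bond ends up next to C4.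

## Alternatives that were turned down

Alternative 1: The bond between the gem-dimethyl carbon C4 and the ring-fusion carbon C3a is cut, leading from ketone A1 back to the cyclopentenyl ketone A2, whose acyl chain ends in an isopropenyl group. In the forward step an iron-hydride hydrogen-atom-transfer system turns the isopropenyl group into the tertiary C4 radical, which adds to the β-carbon of the enone and closes the cycloheptanone; reduction and protonation then set C8a.
- For it: the most congested bond of the ring system is made under mild radical conditions, A2 is an open, easily assembled precursor, and A1 is reached in clearly fewer steps than my compound 37, which stands at the same stage. On step economy this alternative is stronger.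
- Against it: the seven-membered closure competes with simple reduction of the tertiary radical. The face of the cyclopentene attacked at C3a is decided only by the difference between a methyl group and an acetate arm on C1, and C8a is then set by protonation of an enolisable centre.
- Comparison: the chosen route is longer, but the ring tether and the alkene geometry fix C1 relative to C3a and C8a in one pericyclic step, and the side-chain problem is the same in both routes.

Alternative 2: The ring O–CH2 bond of the lactone is cut, leading from lactone A3 back to the 3-substituted cyclobutanone A4. In the forward step aqueous peroxide and a chiral Brønsted acid insert oxygen next to the carbonyl of A4 in a desymmetrising Baeyer–Villiger reaction and fix C4″.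
- For it: C4″ is set by the catalyst and not by the substrate, there is no regiochemical question because the two migrating CH2 groups are equivalent, and C1′ and C4″ are decoupled. On the control of C4″ this is stronger than my step 19, which sets C1′ and C4″ together under substrate control.
- Against it: it solves only the end of the synthesis. A4 needs C1′ to be made beforehand next to the quaternary carbon, a cyclobutanone to be built on a hindered alkene, and later hydroxylation at C3″ and exchange of the benzyl ether. The catalyst also has to override three resident stereocentres, and the acidic peroxide is not kind to the ketal.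
- Comparison: it gives no answer for the hydroazulene and would have to be grafted onto a core synthesis such as the present one, at the price of several more steps than the single Michael/hydroxylation step.

Alternative 3: The C3a–C8a bond is cut and C3a is reconnected to C8, leading from ester A5 back to the trans-decalin mesylate A6, to be derived from (+)-sclareolide A7. In the forward step buffered solvolysis of the equatorial mesylate lets the antiperiplanar ring-fusion bond migrate to the ionising carbon, so that the two six-membered rings become the five- and the seven-membered ring; the C8 cation then loses a methyl proton to give the methylidene.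
- For it: absolute configuration, gem-dimethyl group and the angular methyl come from the chiral pool, the migration is stereospecific and gives the cis ring fusion, and the methylidene appears without a separate step. On absolute stereocontrol and on the brevity of the key step this is stronger.
- Against it: A7 carries the acetic acid chain on the carbon that must bear the leaving group and the oxygen on the carbon that must become quaternary, so A6 is many steps away. The second ring bond antiperiplanar to the mesylate can migrate as well, the tertiary cation can also give ring alkenes, and the methylidene then has to survive the whole endgame.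
- Comparison: the chosen route pays with more steps before the key step but concentrates its risk in one step of predictable geometry and keeps C8 masked until the end.

Key step: step 12

Assumption: the (S,R,R)-phosphoramidite is taken to deliver the alkyl group to the same enone face as in unsubstituted cycloalkenones (which corresponds to the required C3a configuration); should the sense be reversed on 13, the enantiomeric ligand is used.

## Route

Step 1
Reactants: 1 3-methylcyclohex-2-en-1-one
Product: 2 [(3,3-dimethylcyclohex-1-en-1-yl)oxy]trimethylsilane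
Conditions: MeMgBr, CuBr·SMe2 (5 mol %), Me3SiCl, THF, −78 → 0 °C; Et3N
Reagents that add atoms: methylmagnesium bromide (C[Mg]Br); chlorotrimethylsilane (C[Si](C)(C)Cl)
Why: Copper-catalysed conjugate addition of the Grignard reagent, accelerated by the chlorosilane, builds the gem-dimethyl carbon and traps the enolate regiospecifically as the silyl enol ether. Its double bond points toward the new quaternary carbon, a regiochemistry not available by enolising 3,3-dimethylcyclohexanone, and this decides where the ring is enlarged.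

Step 2
Reactants: 2 [(3,3-dimethylcyclohex-1-en-1-yl)oxy]trimethylsilane
Product: 3 rac-[(5,5-dimethylbicyclo[4.1.0]heptan-1-yl)oxy]trimethylsilane
Conditions: Et2Zn, CH2I2, CH2Cl2, 0 °C → rt
Reagents that add atoms: diiodomethane (ICI)
Why: Simmons–Smith cyclopropanation; the electron-rich enol ether double bond should take up the zinc carbenoid despite the neighbouring quaternary carbon. The stereocentres of 3 are lost in the next step.

Step 3
Reactants: 3 rac-[(5,5-dimethylbicyclo[4.1.0]heptan-1-yl)oxy]trimethylsilane
Product: 5 4,4-dimethylcyclohept-2-en-1-one, via 3-chloro-4,4-dimethylcycloheptan-1-one 4 (not isolated)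
Conditions: FeCl3, DMF, 0 °C → rt; then NaOAc, MeOH, reflux
Reagents that add atoms: none
Why: Oxidative ring opening of the siloxycyclopropane by FeCl3 cleaves the ring-fusion bond to the secondary β-keto radical, which takes up chlorine to give the ring-enlarged β-chloro ketone; acetate then removes HCl by E1cB elimination. This is the standard one-carbon enlargement of a cycloalkanone to a cycloalk-2-enone, and the inserted CH2 lies between the carbonyl and the carbon next to the gem-dimethyl group.

Step 4
Reactants: 5 4,4-dimethylcyclohept-2-en-1-one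
Product: 6 2-iodo-4,4-dimethylcyclohept-2-en-1-one
Conditions: I2, pyridine, CH2Cl2, 0 °C → rt
Reagents that add atoms: iodine (II)
Why: α-Iodination of the enone by reversible conjugate addition of pyridine, iodination of the enolate and elimination. The six-membered analogue with the same neopentyl β-carbon is a standard substrate of this reaction.

Step 5
Reactants: 7 but-2-yn-1-ol
Product: 9 (2Z)-3-iodobut-2-en-1-ol, via cyclic alkenylalanate 8 (not isolated)
Conditions: NaAlH2(OCH2CH2OMe)2, Et2O, 0 °C → rt; then I2, THF, −78 → 0 °C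
Reagents that add atoms: iodine (II)
Why: The alkoxide-bound aluminium hydride delivers hydride to C2 within the complex (trans-hydroalumination) and leaves aluminium on C3 in a five-membered ring, cis to the CH2O group. Iodinolysis with retention should give only the (Z)-iodide.

Step 6
Reactants: 9 (2Z)-3-iodobut-2-en-1-ol
Product: 10 tert-butyl{[(2Z)-3-iodobut-2-en-1-yl]oxy}dimethylsilane
Conditions: t-BuMe2SiCl, imidazole, CH2Cl2, rt
Reagents that add atoms: tert-butyl(chloro)dimethylsilane (CC(C)(C)[Si](C)(C)Cl)
Why: Standard silylation of a primary alcohol. The silyl ether tolerates the organolithium, organozinc and Lewis-acid steps and is removed by fluoride.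

Step 7
Reactants: 10 tert-butyl{[(2Z)-3-iodobut-2-en-1-yl]oxy}dimethylsilane; 6 2-iodo-4,4-dimethylcyclohept-2-en-1-one
Product: 13 2-[(2Z)-4-{[tert-butyl(dimethyl)silyl]oxy}but-2-en-2-yl]-4,4-dimethylcyclohept-2-en-1-one, via alkenyllithium 11 (not isolated), via alkenylzinc chloride 12 (not isolated)
Conditions: t-BuLi (2 equiv), Et2O, −78 °C; ZnCl2, THF, −78 → 0 °C; then 6, Pd(PPh3)4 (5 mol %), THF, rt
Reagents that add atoms: none
Why: Iodine–lithium exchange and transmetalation to zinc keep the alkene geometry; the lithium stage is held at −78 °C to avoid 1,4-migration of silicon from oxygen to carbon. Negishi coupling of an alkenylzinc with an α-iodoenone is an established α-alkenylation of enones.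

Step 8
Reactants: 13 2-[(2Z)-4-{[tert-butyl(dimethyl)silyl]oxy}but-2-en-2-yl]-4,4-dimethylcyclohept-2-en-1-one; 14 ethyl 3-iodopropanoate
Product: 17 ethyl 3-[(1R,2R)-2-[(2Z)-4-{[tert-butyl(dimethyl)silyl]oxy}but-2-en-2-yl]-7,7-dimethyl-3-oxocycloheptyl]propanoate, via bis(3-ethoxy-3-oxopropyl)zinc 15 (not isolated), via zinc enolate 16 (not isolated)
Conditions: 14, Et2Zn, CuI (cat.), 50 °C, volatiles removed; then 13, Cu(OTf)2 (3 mol %), (S,R,R)-binaphthyl N,N-bis(1-phenylethyl)phosphoramidite (6 mol %), toluene, −30 → 0 °C; then 2,6-di-tert-butyl-4-methylphenol, THF, −78 °C; pH 7 buffer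
Reagents that add atoms: none
Why: Iodine–zinc exchange gives the ester-stabilised diorganozinc, which adds 1,4 to the enone under copper/phosphoramidite catalysis; the ligand selects the enone face and so sets C3a. The zinc enolate is protonated at −78 °C by a hindered phenol on the face away from the new pseudoaxial C3a chain (kinetic protonation), which should place the alkenyl group cis to it.

Step 9
Reactants: 17 ethyl 3-[(1R,2R)-2-[(2Z)-4-{[tert-butyl(dimethyl)silyl]oxy}but-2-en-2-yl]-7,7-dimethyl-3-oxocycloheptyl]propanoate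
Product: 18 ethyl 3-[(6R,7R)-6-[(2Z)-4-{[tert-butyl(dimethyl)silyl]oxy}but-2-en-2-yl]-8,8-dimethyl-1,4-dioxaspiro[4.6]undecan-7-yl]propanoate
Conditions: Me3SiOCH2CH2OSiMe3, Me3SiOTf (5 mol %), CH2Cl2, −78 → −30 °C; pyridine
Reagents that add atoms: 1,2-bis(trimethylsilyloxy)ethane (C[Si](C)(C)OCCO[Si](C)(C)C)
Why: Aprotic low-temperature ketalisation with the bis-silyl ether of the diol should proceed without enolisation, so the labile centre next to the ketone and the position of the β,γ-double bond are kept. Once the ketal is on, that centre is no longer epimerisable and C8 is masked for all base and hydride steps.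

Step 10
Reactants: 18 ethyl 3-[(6R,7R)-6-[(2Z)-4-{[tert-butyl(dimethyl)silyl]oxy}but-2-en-2-yl]-8,8-dimethyl-1,4-dioxaspiro[4.6]undecan-7-yl]propanoate
Product: 20 3-[(6R,7R)-6-[(2Z)-4-hydroxybut-2-en-2-yl]-8,8-dimethyl-1,4-dioxaspiro[4.6]undecan-7-yl]propanoic acid, via hydroxy ester 19 (not isolated)
Conditions: Bu4NF, THF, 0 °C → rt; then LiOH, THF/MeOH/H2O, rt; 0.5 M HCl to pH 5, 0 °C
Reagents that add atoms: lithium hydroxide ([Li+].[OH-])
Why: Fluoride desilylation followed by saponification. The ketal is stable to both and to the brief, cold acidification to pH 5.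

Step 11
Reactants: 20 3-[(6R,7R)-6-[(2Z)-4-hydroxybut-2-en-2-yl]-8,8-dimethyl-1,4-dioxaspiro[4.6]undecan-7-yl]propanoic acid
Product: 22 cis-fused nine-membered (Z)-allylic lactone formed from 20 by joining its carboxyl group to its allylic hydroxyl group, via mixed anhydride 21 (not isolated)
Conditions: 2,4,6-trichlorobenzoyl chloride, Et3N, THF, rt; then slow addition to DMAP, toluene, 80 °C (about 1 mM)
Reagents that add atoms: none
Why: Yamaguchi macrolactonisation through the mixed anhydride under high dilution. The (Z)-alkene and the cis arrangement of the two arms on the cycloheptane hold the hydroxyl and the acyl group on the same side, which should favour ring closure over oligomerisation.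

Step 12
Reactants: 22 cis-fused nine-membered (Z)-allylic lactone
Product: 25 (1S,2R,3aR,8aR)-1-ethenyl-8,8-(ethane-1,2-diyldioxy)-1,4,4-trimethyldecahydroazulene-2-carboxylic acid, via silyl ketene acetal 23 (not isolated), via trimethylsilyl ester 24 (not isolated)
Conditions: LiN(iPr)2, Me3SiCl/Et3N, THF, −78 °C; then toluene, 105 °C; H2O, pH 5 buffer
Reagents that add atoms: none
Why: LiN(iPr)2 removes a proton from C2, the only acidic C–H of 22 (the ketal masks C8), and Me3SiCl present in the flask traps the enolate as silyl ketene acetal 23 before it can condense or eliminate. On heating, 23 should undergo a suprafacial [3,3] shift in which C1–C2 forms as the O–C2′ bond breaks, giving silyl ester 24 and, after hydrolytic work-up, acid 25; the closest known reaction type is the Ireland–Claisen ring contraction of medium-ring allylic lactones to cis-2-alkenylcycloalkanecarboxylic acids. The cyclopentane is closed by a transannular 5-exo-type C–C bond formation inside the nine-membered ring, and because the ketene acetal and the alkene are both cis double bonds within that ring the six-atom array can only be boat-like. C1 is set by two elements acting in the same sense: allylic 1,3-strain in the (Z)-alkene holds H8a in the alkene plane next to C2′, so that C2, tethered through C3 to C3a, reaches C1 on the face that leaves the new vinyl group cis to H8a and H3a and the methyl group cis to C8, and the four-atom loop C1′–C2′–O–C(OSi) then lies over the convex face of the forming cis-bicycle, away from the ketal and the gem-dimethyl group. C2 is set by the boat geometry (carboxyl cis to vinyl) and is of no consequence, since it becomes CH2 in step 15. The step needs face selectivity at C1 and clean enolisation at C2; the first is secured by the ring fusion and the alkene geometry, the second by the internal silyl quench.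

Step 13
Reactants: 25 (1S,2R,3aR,8aR)-1-ethenyl-8,8-(ethane-1,2-diyldioxy)-1,4,4-trimethyldecahydroazulene-2-carboxylic acid
Product: 28 cis-fused δ-lactone formed from hydroxy acid 27 by joining the C2 carboxyl group to the oxygen of the 2-hydroxyethyl group on C1, via bis-borane adduct 26 (not isolated), via hydroxy acid 27 (not isolated)
Conditions: 9-BBN (3 equiv), THF, 0 °C → rt; NaOH, H2O2, 0 °C; citric acid to pH 4; pyridinium p-toluenesulfonate (cat.), CH2Cl2, rt
Reagents that add atoms: hydrogen peroxide (OO)
Why: 9-BBN first converts the acid into its acyloxyborane and then hydroborates the neopentyl vinyl group at the terminal carbon; oxidation gives the primary alcohol, which closes onto the cis carboxyl group as a neutral, easily purified lactone. The vinyl group is consumed here, before the radical step, because a C2 radical next to a vinyl-bearing quaternary carbon could rearrange by 1,2-vinyl migration.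

Step 14
Reactants: 28 cis-fused δ-lactone
Product: 31 (1S,2R,3aR,8aR)-1-(2-{[tert-butyl(dimethyl)silyl]oxy}ethyl)-8,8-(ethane-1,2-diyldioxy)-1,4,4-trimethyldecahydroazulene-2-carboxylic acid, via potassium hydroxy carboxylate 29 (not isolated), via bis-silyl derivative 30 (not isolated)
Conditions: KOH, MeOH/H2O, 50 °C, evaporate; t-BuMe2SiCl, imidazole, DMF, rt; K2CO3, MeOH/THF/H2O, rt; dil. HCl to pH 5
Reagents that add atoms: potassium hydroxide ([K+].[OH-]); tert-butyl(chloro)dimethylsilane (CC(C)(C)[Si](C)(C)Cl)
Why: Hydroxide opens the lactone, silylation of the dry salt gives the silyl ether/silyl ester, and carbonate cleaves only the far more labile silyl ester. The C2 acid is thus set free while the side-chain oxygen is blocked and cannot re-lactonise.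

Step 15
Reactants: 31 (1S,2R,3aR,8aR)-1-(2-{[tert-butyl(dimethyl)silyl]oxy}ethyl)-8,8-(ethane-1,2-diyldioxy)-1,4,4-trimethyldecahydroazulene-2-carboxylic acid
Product: 33 tert-butyl{2-[(1S,3aR,8aR)-8,8-(ethane-1,2-diyldioxy)-1,4,4-trimethyldecahydroazulen-1-yl]ethoxy}dimethylsilane, via thiohydroxamate ester 32 (not isolated)
Conditions: N-hydroxypyridine-2-thione, DCC, DMAP (cat.), CH2Cl2, rt, dark; then t-BuSH, toluene, hν (visible), 20 °C
Reagents that add atoms: none
Why: Barton decarboxylation: photolysis of the thiohydroxamate ester releases CO2 and the secondary C2 radical, which is reduced by the thiol in a chain. With no alkene left in the molecule the radical has no rearrangement channel, and the C2 stereocentre disappears.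

Step 16
Reactants: 33 tert-butyl{2-[(1S,3aR,8aR)-8,8-(ethane-1,2-diyldioxy)-1,4,4-trimethyldecahydroazulen-1-yl]ethoxy}dimethylsilane
Product: 34 2-[(1S,3aR,8aR)-8,8-(ethane-1,2-diyldioxy)-1,4,4-trimethyldecahydroazulen-1-yl]ethan-1-ol
Conditions: Bu4NF, THF, rt
Reagents that add atoms: none
Why: Fluoride cleavage of the primary silyl ether; the ketal is inert.

Step 17
Reactants: 34 2-[(1S,3aR,8aR)-8,8-(ethane-1,2-diyldioxy)-1,4,4-trimethyldecahydroazulen-1-yl]ethan-1-ol
Product: 36 2-[(1S,3aR,8aR)-8,8-(ethane-1,2-diyldioxy)-1,4,4-trimethyldecahydroazulen-1-yl]acetic acid, via aldehyde 35 (not isolated)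
Conditions: TEMPO (cat.), PhI(OAc)2, MeCN/pH 7 buffer, rt
Reagents that add atoms: water (O)
Why: Oxoammonium-mediated oxidation of the primary alcohol to the aldehyde and, through its hydrate, to the acid. The buffered medium protects the ketal.

Step 18
Reactants: 36 2-[(1S,3aR,8aR)-8,8-(ethane-1,2-diyldioxy)-1,4,4-trimethyldecahydroazulen-1-yl]acetic acid
Product: 37 benzyl 2-[(1S,3aR,8aR)-8,8-(ethane-1,2-diyldioxy)-1,4,4-trimethyldecahydroazulen-1-yl]acetate
Conditions: BnBr, K2CO3, DMF, rt
Reagents that add atoms: benzyl bromide (BrCc1ccccc1)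
Why: O-Alkylation of the carboxylate, which is insensitive to the hindrance next to the carboxyl carbon. The benzyl ester can later be removed without acid or base.

Step 19
Reactants: 37 benzyl 2-[(1S,3aR,8aR)-8,8-(ethane-1,2-diyldioxy)-1,4,4-trimethyldecahydroazulen-1-yl]acetate; 38 furan-2(5H)-one
Product: 41 benzyl (2R)-2-[(1R,3aR,8aR)-8,8-(ethane-1,2-diyldioxy)-1,4,4-trimethyldecahydroazulen-1-yl]-2-[(3R,4S)-4-hydroxy-5-oxooxolan-3-yl]acetate, via lithium ester enolate 39 (not isolated), via lithium lactone enolate 40 (not isolated)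
Conditions: LiN(iPr)2, THF, −78 °C; 38, −78 °C; then 2-(phenylsulfonyl)-3-phenyloxaziridine, −78 °C; aq. NH4Cl
Reagents that add atoms: 2-(phenylsulfonyl)-3-phenyloxaziridine (O=S(=O)(c1ccccc1)N1OC1c1ccccc1)
Why: Michael addition of the ester enolate to the butenolide, then electrophilic hydroxylation of the lactone enolate. With C8a lying in the enolate plane next to H1′ (allylic strain), 38 should approach C1′ past the C1 methyl group rather than past the ring CH2, and an open transition state with the bulky C1 substituent anti to C3″ and the ester group clear of the lactone ring should set C4″. The oxaziridine then attacks 40 opposite the new C4″ substituent, giving the trans hydroxy lactone.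

Step 20
Reactants: 41 benzyl (2R)-2-[(1R,3aR,8aR)-8,8-(ethane-1,2-diyldioxy)-1,4,4-trimethyldecahydroazulen-1-yl]-2-[(3R,4S)-4-hydroxy-5-oxooxolan-3-yl]acetate
Product: 42 (2R)-2-[(1R,3aR,8aR)-8,8-(ethane-1,2-diyldioxy)-1,4,4-trimethyldecahydroazulen-1-yl]-2-[(3R,4S)-4-hydroxy-5-oxooxolan-3-yl]acetic acid
Conditions: H2 (1 atm), Pd/C, EtOAc, rt
Reagents that add atoms: none
Why: Hydrogenolysis of the benzyl ester under neutral conditions. Ketal, lactone and the stereocentre next to the carboxyl group are untouched, and no alkene is present at this stage.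

Step 21
Reactants: 42 (2R)-2-[(1R,3aR,8aR)-8,8-(ethane-1,2-diyldioxy)-1,4,4-trimethyldecahydroazulen-1-yl]-2-[(3R,4S)-4-hydroxy-5-oxooxolan-3-yl]acetic acid
Product: 43 (3S,4R)-4-{(1R)-1-[(1S,3aR,8aR)-8,8-(ethane-1,2-diyldioxy)-1,4,4-trimethyldecahydroazulen-1-yl]-2-hydroxyethyl}-3-hydroxyoxolan-2-one
Conditions: BH3·SMe2, THF, 0 °C → rt; MeOH
Reagents that add atoms: none
Why: Borane reduces the carboxylic acid through its acyloxyborane much faster than it reduces the lactone, and this mechanism copes with the hindered acid. C8 is still a ketal, so there is neither an alkene nor a ketone for the reagent to attack.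

Step 22
Reactants: 43 (3S,4R)-4-{(1R)-1-[(1S,3aR,8aR)-8,8-(ethane-1,2-diyldioxy)-1,4,4-trimethyldecahydroazulen-1-yl]-2-hydroxyethyl}-3-hydroxyoxolan-2-one
Product: 44 (3S,4R)-4-{(1R)-2-acetoxy-1-[(1S,3aR,8aR)-8,8-(ethane-1,2-diyldioxy)-1,4,4-trimethyldecahydroazulen-1-yl]ethyl}-2-oxooxolan-3-yl acetate
Conditions: Ac2O, pyridine, DMAP (cat.), CH2Cl2, rt
Reagents that add atoms: acetic anhydride (CC(=O)OC(C)=O)
Why: Acylation of the primary and the secondary hydroxyl group. Capping both before the ketal is opened prevents the C2′ hydroxyl from forming a cyclic ketal with C8.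

Step 23
Reactants: 44 (3S,4R)-4-{(1R)-2-acetoxy-1-[(1S,3aR,8aR)-8,8-(ethane-1,2-diyldioxy)-1,4,4-trimethyldecahydroazulen-1-yl]ethyl}-2-oxooxolan-3-yl acetate
Product: 45 (3S,4R)-4-{(1R)-2-acetoxy-1-[(1S,3aR,8aR)-1,4,4-trimethyl-8-oxodecahydroazulen-1-yl]ethyl}-2-oxooxolan-3-yl acetate
Conditions: pyridinium p-toluenesulfonate, acetone/H2O, 50 °C
Reagents that add atoms: water (O)
Why: Mild acid hydrolysis of the dioxolane. The conditions should be too weak to enolise the hindered ketone toward C8a or to cleave the acetates.

Step 24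
Reactants: 45 (3S,4R)-4-{(1R)-2-acetoxy-1-[(1S,3aR,8aR)-1,4,4-trimethyl-8-oxodecahydroazulen-1-yl]ethyl}-2-oxooxolan-3-yl acetate
Product: 46 (3S,4R)-4-{(1R)-2-acetoxy-1-[(1R,3aR,8aS)-1,4,4-trimethyl-8-methylidenedecahydroazulen-1-yl]ethyl}-2-oxooxolan-3-yl acetate (CNP0234964.1)
Conditions: Zn, CH2Br2, TiCl4, THF/CH2Cl2, 0 °C → rt
Reagents that add atoms: dibromomethane (BrCBr)
Why: Methylenation of the ketone with the non-basic Zn/CH2Br2/TiCl4 reagent, which is selective for ketones over esters and lactones. It does not epimerise the α-carbon C8a and cannot eliminate the α-acetoxy group.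

## Compound list

1 | 3-methylcyclohex-2-en-1-one | CC1=CC(=O)CCC1 | starting material
2 | [(3,3-dimethylcyclohex-1-en-1-yl)oxy]trimethylsilane | C[Si](C)(C)OC1=CC(C)(C)CCC1 | intermediate
3 | rac-[(5,5-dimethylbicyclo[4.1.0]heptan-1-yl)oxy]trimethylsilane | C[Si](C)(C)OC12CC1C(C)(C)CCC2 | intermediate
4 | rac-3-chloro-4,4-dimethylcycloheptan-1-one | O=C1CC(Cl)C(C)(C)CCC1 | intermediate
5 | 4,4-dimethylcyclohept-2-en-1-one | O=C1C=CC(C)(C)CCC1 | intermediate
6 | 2-iodo-4,4-dimethylcyclohept-2-en-1-one | O=C1C(I)=CC(C)(C)CCC1 | intermediate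
7 | but-2-yn-1-ol | CC#CCO | starting material
8 | sodium 2,2-bis(2-methoxyethoxy)-3-methyl-2,5-dihydro-1,2-oxaluminol-2-uide (cyclic alkenylalanate) | CC1=CCO[Al-]1(OCCOC)OCCOC.[Na+] | intermediate
9 | (2Z)-3-iodobut-2-en-1-ol | C/C(I)=C/CO | intermediate
10 | tert-butyl{[(2Z)-3-iodobut-2-en-1-yl]oxy}dimethylsilane | C/C(I)=C/CO[Si](C)(C)C(C)(C)C | intermediate
11 | [(2E)-4-{[tert-butyl(dimethyl)silyl]oxy}but-2-en-2-yl]lithium (lithium cis to the CH2O group) | C/C([Li])=C/CO[Si](C)(C)C(C)(C)C | intermediate
12 | chloro[(2Z)-4-{[tert-butyl(dimethyl)silyl]oxy}but-2-en-2-yl]zinc | C/C([Zn]Cl)=C/CO[Si](C)(C)C(C)(C)C | intermediate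
13 | 2-[(2Z)-4-{[tert-butyl(dimethyl)silyl]oxy}but-2-en-2-yl]-4,4-dimethylcyclohept-2-en-1-one | O=C1C(/C(C)=C\CO[Si](C)(C)C(C)(C)C)=CC(C)(C)CCC1 | intermediate
14 | ethyl 3-iodopropanoate | CCOC(=O)CCI | starting material
15 | bis(3-ethoxy-3-oxopropyl)zinc | CCOC(=O)CC[Zn]CCC(=O)OCC | intermediate
16 | ethyl 3-[(1S)-2-[(2Z)-4-{[tert-butyl(dimethyl)silyl]oxy}but-2-en-2-yl]-3-{[(3-ethoxy-3-oxopropyl)zincio]oxy}-7,7-dimethylcyclohept-2-en-1-yl]propanoate (zinc enolate) | CCOC(=O)CC[C@H]1C(C)(C)CCCC(O[Zn]CCC(=O)OCC)=C1/C(C)=C\CO[Si](C)(C)C(C)(C)C | intermediate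
17 | ethyl 3-[(1R,2R)-2-[(2Z)-4-{[tert-butyl(dimethyl)silyl]oxy}but-2-en-2-yl]-7,7-dimethyl-3-oxocycloheptyl]propanoate | O=C1CCCC(C)(C)[C@H](CCC(=O)OCC)[C@@H]1/C(C)=C\CO[Si](C)(C)C(C)(C)C | intermediate
18 | ethyl 3-[(6R,7R)-6-[(2Z)-4-{[tert-butyl(dimethyl)silyl]oxy}but-2-en-2-yl]-8,8-dimethyl-1,4-dioxaspiro[4.6]undecan-7-yl]propanoate | O1CCOC12CCCC(C)(C)[C@H](CCC(=O)OCC)[C@@H]2/C(C)=C\CO[Si](C)(C)C(C)(C)C | intermediate
19 | ethyl 3-[(6R,7R)-6-[(2Z)-4-hydroxybut-2-en-2-yl]-8,8-dimethyl-1,4-dioxaspiro[4.6]undecan-7-yl]propanoate | O1CCOC12CCCC(C)(C)[C@H](CCC(=O)OCC)[C@@H]2/C(C)=C\CO | intermediate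
20 | 3-[(6R,7R)-6-[(2Z)-4-hydroxybut-2-en-2-yl]-8,8-dimethyl-1,4-dioxaspiro[4.6]undecan-7-yl]propanoic acid | O1CCOC12CCCC(C)(C)[C@H](CCC(O)=O)[C@@H]2/C(C)=C\CO | intermediate
21 | 3-[(6R,7R)-6-[(2Z)-4-hydroxybut-2-en-2-yl]-8,8-dimethyl-1,4-dioxaspiro[4.6]undecan-7-yl]propanoic 2,4,6-trichlorobenzoic anhydride | O1CCOC12CCCC(C)(C)[C@H](CCC(=O)OC(=O)c3c(Cl)cc(Cl)cc3Cl)[C@@H]2/C(C)=C\CO | intermediate
22 | nine-membered (Z)-allylic lactone of 20, cis-fused to the ketalised cycloheptane; ring atoms C8a, C1, C1′, C2′, O, C(=O), C2, C3, C3a; (6R,7R) in the spiro numbering of 20 | O1CCOC12CCCC(C)(C)[C@@H]3CCC(=O)OC/C=C(C)\[C@H]23 | intermediate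
23 | trimethylsilyl ketene acetal of 22 (both ring double bonds cis within the ring) | O1CCOC12CCCC(C)(C)[C@@H]3C/C=C(/O[Si](C)(C)C)OC/C=C(C)\[C@H]23 | intermediate
24 | trimethylsilyl (1S,2R,3aR,8aR)-1-ethenyl-8,8-(ethane-1,2-diyldioxy)-1,4,4-trimethyldecahydroazulene-2-carboxylate | O1CCOC12CCCC(C)(C)[C@@H]3C[C@@H](C(=O)O[Si](C)(C)C)[C@@](C)(C=C)[C@H]23 | intermediate
25 | (1S,2R,3aR,8aR)-1-ethenyl-8,8-(ethane-1,2-diyldioxy)-1,4,4-trimethyldecahydroazulene-2-carboxylic acid | O1CCOC12CCCC(C)(C)[C@@H]3C[C@@H](C(O)=O)[C@@](C)(C=C)[C@H]23 | intermediate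
26 | bis(9-borabicyclo[3.3.1]nonan-9-yl) adduct of 25 (acyloxyborane at the C2 carboxyl, B-alkyl at the former vinyl terminus) | O1CCOC12CCCC(C)(C)[C@@H]3C[C@@H](C(=O)OB4C5CCCC4CCC5)[C@@](C)(CCB4C5CCCC4CCC5)[C@H]23 | intermediate
27 | (1S,2R,3aR,8aR)-8,8-(ethane-1,2-diyldioxy)-1-(2-hydroxyethyl)-1,4,4-trimethyldecahydroazulene-2-carboxylic acid | O1CCOC12CCCC(C)(C)[C@@H]3C[C@@H](C(O)=O)[C@@](C)(CCO)[C@H]23 | intermediate
28 | δ-lactone of 27 (C2 carboxyl to the oxygen of the 2-hydroxyethyl group, cis-fused to the cyclopentane) | O1CCOC12CCCC(C)(C)[C@@H]3C[C@H]4C(=O)OCC[C@@]4(C)[C@H]23 | intermediate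
29 | potassium (1S,2R,3aR,8aR)-8,8-(ethane-1,2-diyldioxy)-1-(2-hydroxyethyl)-1,4,4-trimethyldecahydroazulene-2-carboxylate | O1CCOC12CCCC(C)(C)[C@@H]3C[C@@H](C([O-])=O)[C@@](C)(CCO)[C@H]23.[K+] | intermediate
30 | tert-butyldimethylsilyl (1S,2R,3aR,8aR)-1-(2-{[tert-butyl(dimethyl)silyl]oxy}ethyl)-8,8-(ethane-1,2-diyldioxy)-1,4,4-trimethyldecahydroazulene-2-carboxylate | O1CCOC12CCCC(C)(C)[C@@H]3C[C@@H](C(=O)O[Si](C)(C)C(C)(C)C)[C@@](C)(CCO[Si](C)(C)C(C)(C)C)[C@H]23 | intermediate
31 | (1S,2R,3aR,8aR)-1-(2-{[tert-butyl(dimethyl)silyl]oxy}ethyl)-8,8-(ethane-1,2-diyldioxy)-1,4,4-trimethyldecahydroazulene-2-carboxylic acid | O1CCOC12CCCC(C)(C)[C@@H]3C[C@@H](C(O)=O)[C@@](C)(CCO[Si](C)(C)C(C)(C)C)[C@H]23 | intermediate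
32 | 2-thioxopyridin-1(2H)-yl (1S,2R,3aR,8aR)-1-(2-{[tert-butyl(dimethyl)silyl]oxy}ethyl)-8,8-(ethane-1,2-diyldioxy)-1,4,4-trimethyldecahydroazulene-2-carboxylate | O1CCOC12CCCC(C)(C)[C@@H]3C[C@@H](C(=O)On4ccccc4=S)[C@@](C)(CCO[Si](C)(C)C(C)(C)C)[C@H]23 | intermediate
33 | tert-butyl{2-[(1S,3aR,8aR)-8,8-(ethane-1,2-diyldioxy)-1,4,4-trimethyldecahydroazulen-1-yl]ethoxy}dimethylsilane | O1CCOC12CCCC(C)(C)[C@@H]3CC[C@@](C)(CCO[Si](C)(C)C(C)(C)C)[C@H]23 | intermediate
34 | 2-[(1S,3aR,8aR)-8,8-(ethane-1,2-diyldioxy)-1,4,4-trimethyldecahydroazulen-1-yl]ethan-1-ol | O1CCOC12CCCC(C)(C)[C@@H]3CC[C@@](C)(CCO)[C@H]23 | intermediate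
35 | 2-[(1S,3aR,8aR)-8,8-(ethane-1,2-diyldioxy)-1,4,4-trimethyldecahydroazulen-1-yl]acetaldehyde | O1CCOC12CCCC(C)(C)[C@@H]3CC[C@@](C)(CC=O)[C@H]23 | intermediate
36 | 2-[(1S,3aR,8aR)-8,8-(ethane-1,2-diyldioxy)-1,4,4-trimethyldecahydroazulen-1-yl]acetic acid | O1CCOC12CCCC(C)(C)[C@@H]3CC[C@@](C)(CC(O)=O)[C@H]23 | intermediate
37 | benzyl 2-[(1S,3aR,8aR)-8,8-(ethane-1,2-diyldioxy)-1,4,4-trimethyldecahydroazulen-1-yl]acetate | O1CCOC12CCCC(C)(C)[C@@H]3CC[C@@](C)(CC(=O)OCc4ccccc4)[C@H]23 | intermediate
38 | furan-2(5H)-one | O=C1OCC=C1 | starting material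
39 | lithium enolate of 37 (C1 substituent trans to O–Li) | O1CCOC12CCCC(C)(C)[C@@H]3CC[C@@](C)(/C=C(/[O-])OCc4ccccc4)[C@H]23.[Li+] | intermediate
40 | lithium lactone enolate: Michael adduct of 39 and 38 before hydroxylation | O1CCOC12CCCC(C)(C)[C@@H]3CC[C@@](C)([C@H](C(=O)OCc4ccccc4)[C@@H]5COC([O-])=C5)[C@H]23.[Li+] | intermediate
41 | benzyl (2R)-2-[(1R,3aR,8aR)-8,8-(ethane-1,2-diyldioxy)-1,4,4-trimethyldecahydroazulen-1-yl]-2-[(3R,4S)-4-hydroxy-5-oxooxolan-3-yl]acetate | O1CCOC12CCCC(C)(C)[C@@H]3CC[C@@](C)([C@H](C(=O)OCc4ccccc4)[C@@H]5COC(=O)[C@H]5O)[C@H]23 | intermediate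
42 | (2R)-2-[(1R,3aR,8aR)-8,8-(ethane-1,2-diyldioxy)-1,4,4-trimethyldecahydroazulen-1-yl]-2-[(3R,4S)-4-hydroxy-5-oxooxolan-3-yl]acetic acid | O1CCOC12CCCC(C)(C)[C@@H]3CC[C@@](C)([C@H](C(O)=O)[C@@H]5COC(=O)[C@H]5O)[C@H]23 | intermediate
43 | (3S,4R)-4-{(1R)-1-[(1S,3aR,8aR)-8,8-(ethane-1,2-diyldioxy)-1,4,4-trimethyldecahydroazulen-1-yl]-2-hydroxyethyl}-3-hydroxyoxolan-2-one | O1CCOC12CCCC(C)(C)[C@@H]3CC[C@@](C)([C@H](CO)[C@@H]5COC(=O)[C@H]5O)[C@H]23 | intermediate
44 | (3S,4R)-4-{(1R)-2-acetoxy-1-[(1S,3aR,8aR)-8,8-(ethane-1,2-diyldioxy)-1,4,4-trimethyldecahydroazulen-1-yl]ethyl}-2-oxooxolan-3-yl acetate | O1CCOC12CCCC(C)(C)[C@@H]3CC[C@@](C)([C@H](COC(C)=O)[C@@H]5COC(=O)[C@H]5OC(C)=O)[C@H]23 | intermediate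
45 | (3S,4R)-4-{(1R)-2-acetoxy-1-[(1S,3aR,8aR)-1,4,4-trimethyl-8-oxodecahydroazulen-1-yl]ethyl}-2-oxooxolan-3-yl acetate | O=C1CCCC(C)(C)[C@@H]2CC[C@@](C)([C@H](COC(C)=O)[C@@H]3COC(=O)[C@H]3OC(C)=O)[C@H]12 | intermediate
46 | (3S,4R)-4-{(1R)-2-acetoxy-1-[(1R,3aR,8aS)-1,4,4-trimethyl-8-methylidenedecahydroazulen-1-yl]ethyl}-2-oxooxolan-3-yl acetate (CNP0234964.1) | C=C1CCCC(C)(C)[C@@H]2CC[C@@](C)([C@H](COC(C)=O)[C@@H]3COC(=O)[C@H]3OC(C)=O)[C@H]12 | target

## Step count and least certain steps

Total: 24 steps. Longest linear sequence: 22 steps (steps 1 to 4 and 7 to 24, from 1); steps 5 and 6 are the two-step branch from 7 to 10.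

Step 12 (key step).
- What may go wrong: slow or incomplete enolisation and silylation of the strained lactone; a [3,3] shift that is sluggish at the fully substituted alkene terminus, so that the ketene acetal decomposes or reverts to 22 on work-up; or bond formation on the other face of C1.
- Fallback: it sets out from hydroxy ester 19 (step 10 stopped after the fluoride stage) and returns at 25. The allylic alcohol is converted with MsCl, LiCl and 2,4,6-collidine in DMF into ethyl 3-[(6R,7R)-6-[(2Z)-4-chlorobut-2-en-2-yl]-8,8-dimethyl-1,4-dioxaspiro[4.6]undecan-7-yl]propanoate F1. Treatment with KN(SiMe3)2 in THF from −78 to 0 °C should close the cyclopentane by intramolecular SN2′ alkylation of the ester enolate at C1 (5-exo, favoured over the seven-membered SN2 closure). The same allylic-strain conformer of the (Z)-alkene should again place the vinyl group cis to H8a, giving ethyl (1S,2R,3aR,8aR)-1-ethenyl-8,8-(ethane-1,2-diyldioxy)-1,4,4-trimethyldecahydroazulene-2-carboxylate F2. Hydrolysis with KOH in aqueous ethanol at reflux gives 25. The C2 configuration of F2 is not secured by this closure and does not matter, because C2 becomes CH2 in step 15; a C2 epimer would be taken through steps 13 to 15 as the open hydroxy acid.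

Step 8.
- What may go wrong: low reactivity of the α-substituted enone with its neopentyl β-carbon toward the zinc reagent; erosion of enantioselectivity; and loss of the cis relationship through O-protonation and equilibration of the doubly activated centre before the ketal is on.
- Fallback: it sets out from 5 and returns at 17, running the enantio-determining addition on the unhindered parent enone. Reagent 15 is added to 5 with the same Cu(OTf)2/phosphoramidite catalyst and the enolate is trapped with Me3SiCl/Et3N as ethyl 3-[(1R)-7,7-dimethyl-3-(trimethylsilyloxy)cyclohept-2-en-1-yl]propanoate F3. Palladium-catalysed α-alkenylation of this regiodefined enol ether with iodide 10 (Pd2(dba)3, P(t-Bu)3, Bu3SnF, toluene, 80 °C) should give the thermodynamically preferred ethyl 3-[(1R,2S)-2-[(2Z)-4-{[tert-butyl(dimethyl)silyl]oxy}but-2-en-2-yl]-7,7-dimethyl-3-oxocycloheptyl]propanoate F4. Deprotonation at the doubly activated ring carbon with LiN(SiMe3)2 at −78 °C and kinetic reprotonation with the hindered phenol then gives 17.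

Step 11.
- What may go wrong: intermolecular acylation (diolide and oligomer formation) outrunning closure of the nine-membered ring.
- Fallback: it sets out from 20 and returns at 22 with the polarity of the ring closure reversed. Under Mitsunobu conditions (PPh3, diisopropyl azodicarboxylate, toluene, slow addition at high dilution) the primary allylic hydroxyl is activated and the carboxylate closes the ring by O-alkylation, so no activated acyl species is present to oligomerise; no new isolated compound arises (entry F0).

Step 19.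
- What may go wrong: proton transfer from C5 of 38 to the very hindered enolate instead of C–C bond formation, and insufficient discrimination between the two faces of C1′ or of 38, since both rest on substrate control.
- Fallback: it sets out from 37 and returns at 41, using an open-chain acceptor with less acidic γ-hydrogens and closing the lactone afterwards. Enolate 39 is added to methyl (2E)-4-{[tert-butyl(dimethyl)silyl]oxy}but-2-enoate; either enolate geometry is available (LiN(iPr)2 in THF with or without a dipolar cosolvent), which gives a handle on the C1′/C4″ relationship. The adduct is 1-benzyl 5-methyl (2R,3R)-2-[(1R,3aR,8aR)-8,8-(ethane-1,2-diyldioxy)-1,4,4-trimethyldecahydroazulen-1-yl]-3-({[tert-butyl(dimethyl)silyl]oxy}methyl)pentanedioate F5. Bu4NF buffered with AcOH removes the silyl group and the alkoxide lactonises onto the methyl ester to give benzyl (2R)-2-[(1R,3aR,8aR)-8,8-(ethane-1,2-diyldioxy)-1,4,4-trimethyldecahydroazulen-1-yl]-2-[(3R)-5-oxooxolan-3-yl]acetate F6. Enolisation of the lactone with LiN(SiMe3)2 at −78 °C and hydroxylation with the same oxaziridine, anti to the C4″ substituent, gives 41.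

## Further compounds

F1 | step 12 | ethyl 3-[(6R,7R)-6-[(2Z)-4-chlorobut-2-en-2-yl]-8,8-dimethyl-1,4-dioxaspiro[4.6]undecan-7-yl]propanoate | O1CCOC12CCCC(C)(C)[C@H](CCC(=O)OCC)[C@@H]2/C(C)=C\CCl
F2 | step 12 | ethyl (1S,2R,3aR,8aR)-1-ethenyl-8,8-(ethane-1,2-diyldioxy)-1,4,4-trimethyldecahydroazulene-2-carboxylate | O1CCOC12CCCC(C)(C)[C@@H]3C[C@@H](C(=O)OCC)[C@@](C)(C=C)[C@H]23
F3 | step 8 | ethyl 3-[(1R)-7,7-dimethyl-3-(trimethylsilyloxy)cyclohept-2-en-1-yl]propanoate | CCOC(=O)CC[C@H]1C(C)(C)CCCC(O[Si](C)(C)C)=C1
F4 | step 8 | ethyl 3-[(1R,2S)-2-[(2Z)-4-{[tert-butyl(dimethyl)silyl]oxy}but-2-en-2-yl]-7,7-dimethyl-3-oxocycloheptyl]propanoate | O=C1CCCC(C)(C)[C@H](CCC(=O)OCC)[C@H]1/C(C)=C\CO[Si](C)(C)C(C)(C)C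
F0 | step 11 | none | none
F5 | step 19 | 1-benzyl 5-methyl (2R,3R)-2-[(1R,3aR,8aR)-8,8-(ethane-1,2-diyldioxy)-1,4,4-trimethyldecahydroazulen-1-yl]-3-({[tert-butyl(dimethyl)silyl]oxy}methyl)pentanedioate | O1CCOC12CCCC(C)(C)[C@@H]3CC[C@@](C)([C@H](C(=O)OCc4ccccc4)[C@H](CO[Si](C)(C)C(C)(C)C)CC(=O)OC)[C@H]23
F6 | step 19 | benzyl (2R)-2-[(1R,3aR,8aR)-8,8-(ethane-1,2-diyldioxy)-1,4,4-trimethyldecahydroazulen-1-yl]-2-[(3R)-5-oxooxolan-3-yl]acetate | O1CCOC12CCCC(C)(C)[C@@H]3CC[C@@](C)([C@H](C(=O)OCc4ccccc4)[C@@H]5COC(=O)C5)[C@H]23
A1 | alternative 1 | tert-butyl 2-[(1S,3aR,8aR)-1,4,4-trimethyl-8-oxodecahydroazulen-1-yl]acetate | O=C1CCCC(C)(C)[C@@H]2CC[C@@](C)(CC(=O)OC(C)(C)C)[C@H]12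
A2 | alternative 1 | tert-butyl 2-[(1S)-1-methyl-2-(5-methylhex-5-enoyl)cyclopent-2-en-1-yl]acetate | C=C(C)CCCC(=O)C1=CCC[C@@]1(C)CC(=O)OC(C)(C)C
A3 | alternative 2 | (4R)-4-{(1R)-2-(benzyloxy)-1-[(1S,3aR,8aR)-8,8-(ethane-1,2-diyldioxy)-1,4,4-trimethyldecahydroazulen-1-yl]ethyl}oxolan-2-one | O1CCOC12CCCC(C)(C)[C@@H]3CC[C@@](C)([C@H](COCc4ccccc4)[C@@H]4COC(=O)C4)[C@H]23
A4 | alternative 2 | 3-{(1R)-2-(benzyloxy)-1-[(1S,3aR,8aR)-8,8-(ethane-1,2-diyldioxy)-1,4,4-trimethyldecahydroazulen-1-yl]ethyl}cyclobutan-1-one | O1CCOC12CCCC(C)(C)[C@@H]3CC[C@@](C)([C@H](COCc4ccccc4)C4CC(=O)C4)[C@H]23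
A5 | alternative 3 | tert-butyl 2-[(1S,3aR,8aS)-1,4,4-trimethyl-8-methylidenedecahydroazulen-1-yl]acetate | C=C1CCCC(C)(C)[C@@H]2CC[C@@](C)(CC(=O)OC(C)(C)C)[C@H]12
A6 | alternative 3 | tert-butyl 2-[(1S,2S,4aS,8aS)-1-(methanesulfonyloxy)-2,5,5,8a-tetramethyldecahydronaphthalen-2-yl]acetate (equatorial mesylate) | C[C@]12CCCC([C@@H]1CC[C@@](CC(=O)OC(C)(C)C)([C@@H]2OS(C)(=O)=O)C)(C)C
A7 | alternative 3 | (+)-sclareolide, (3aR,5aS,9aS,9bR)-3a,6,6,9a-tetramethyldecahydronaphtho[2,1-b]furan-2(1H)-one | C[C@]12CCCC([C@@H]1CC[C@@]3([C@@H]2CC(=O)O3)C)(C)C
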